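## Retrosynthetic overview

1. Last bond made is C5′–OH: oxidative dearomatisation of the ring B phenol of (2S)-glabrol to its ortho-quinone, reduced in the same flask.
2. C8–prenyl and C3′–prenyl are cut together: double aromatic Claisen shift of the 7,4′-bis(1,1-dimethylallyl) ether of (2S)-liquiritigenin, each arm passing through a non-aromatic cyclohexadienone.
3. Key disconnection C2–C1′: enantioselective dearomatising 1,4-arylation of unprotected 7-hydroxychromone with unprotected 4-hydroxyphenylboronic acid; this sets the only stereocentre.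
4. The chromone comes from resacetophenone and a one-carbon unit (enaminone, then ring closure).
5. Ring order: rings A and B are bought as benzenes; ring C is closed first as a heteroaromatic pyranone (step 1) and then dearomatised to the chiral dihydropyranone (step 2); no other ring is formed and no protecting group is used.

Assumptions: the target is read as (2S) (from the SMILES), flavonoid numbering is used, and prenyl = 3-methylbut-2-enyl. (R)-t-BuPyOx is taken to give the 2S product by analogy with the facial sense known for cyclic enones; if the sense proves opposite, the equally available (S)-ligand is used and nothing else changes. tert-Butyl 2-methylbut-3-en-2-yl carbonate is taken as a catalogue reagent.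

## Route

Step 1
Reactants: 1 2′,4′-dihydroxyacetophenone (resacetophenone, bulk aromatic feedstock)
Product: 3 7-hydroxy-4H-chromen-4-one (7-hydroxychromone), via enaminone 2 (not isolated)
Conditions: DMF-DMA (1.5 equiv), PhMe, 90 °C; evaporate; AcOH, 90 °C
Reagents that add atoms: DMF-DMA (N,N-dimethylformamide dimethyl acetal), COC(OC)N(C)C
Why: Enaminone route to chromones: the methyl ketone condenses with the formamide acetal to the vinylogous amide, and acid-promoted addition of the ortho-phenol to the β-carbon followed by loss of dimethylamine closes the pyranone, the small excess of acetal limiting O-methylation of the free 4-OH.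

Step 2
Reactants: 3 7-hydroxychromone; 4 4-hydroxyphenylboronic acid
Product: 5 (2S)-7-hydroxy-2-(4-hydroxyphenyl)chroman-4-one [(2S)-liquiritigenin]
Conditions: Pd(OCOCF3)2 (5 mol%), (R)-t-BuPyOx [(R)-4-tert-butyl-2-(pyridin-2-yl)-4,5-dihydrooxazole] (6 mol%), NH4PF6 (30 mol%), H2O (5 equiv), ClCH2CH2Cl, 60 °C
Reagents that add atoms: none
Why: Asymmetric conjugate (1,4-) addition of an arylboronic acid under cationic divalent palladium/pyridine-oxazoline catalysis, a known reaction of chromones run here on the unprotected diphenol pair: transmetalation gives an aryl–palladium species that inserts C2=C3 of the pyranone on the face left open by the tert-butyl group of the ligand, water protonates the palladium enolate, the heteroaromatic ring is dearomatised and C2 is set as S, while the base-free medium excludes retro-oxa-Michael racemisation.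

Step 3
Reactants: 5 (2S)-liquiritigenin
Product: 6 (2S)-7-(2-methylbut-3-en-2-yloxy)-2-[4-(2-methylbut-3-en-2-yloxy)phenyl]chroman-4-one
Conditions: tert-butyl 2-methylbut-3-en-2-yl carbonate (3 equiv), Pd(PPh3)4 (5 mol%), THF, 0 °C, 1–2 h
Reagents that add atoms: tert-butyl 2-methylbut-3-en-2-yl carbonate, C=CC(C)(C)OC(=O)OC(C)(C)C
Why: Tsuji–Trost O-allylation under kinetic control: zerovalent palladium ionises the tertiary carbonate to a 1,1-dimethylallyl palladium cation and tert-butoxide, which deprotonates both phenols, and each phenoxide attacks the more substituted allyl terminus, so no external base is present and the flavanone ring and C2 are untouched.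

Step 4
Reactants: 6 bis(1,1-dimethylallyl) ether
Product: 10 glabrol [(2S)-7-hydroxy-2-[4-hydroxy-3-(3-methylbut-2-enyl)phenyl]-8-(3-methylbut-2-enyl)chroman-4-one], via ring A dienone 7 (not isolated), via mono-Claisen phenol 8 (not isolated), via ring B dienone 9 (not isolated)
Conditions: degassed PhMe (0.02 M), sealed tube, 115 °C, 12 h
Reagents that add atoms: none
Why: Double aromatic Claisen rearrangement ([3,3]-sigmatropic shift): each tertiary allyl aryl ether passes through a chair transition state to a non-aromatic 6-prenylcyclohexa-2,4-dienone that tautomerises to the phenol, ring A expected to react mainly at C8 (C7–C8 bond fixation by the vinylogous ester, as in 7-allyloxy-chromones and -coumarins) and ring B at its only distinct ortho position, in an isomerisation that loses no atoms and leaves C2 untouched in neutral solvent (the order of the two shifts is immaterial).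

Step 5
Reactants: 10 glabrol
Product: 12 (2S)-2-[3,4-dihydroxy-5-(3-methylbut-2-enyl)phenyl]-7-hydroxy-8-(3-methylbut-2-enyl)chroman-4-one (target), via ortho-quinone 11 (not isolated)
Conditions: IBX (1.1 equiv), DMF, 0 °C, N2, dark; then aq. Na2S2O4 (3 equiv), 0 °C to rt
Reagents that add atoms: IBX (2-iodoxybenzoic acid), O=C1OI(=O)(O)c2ccccc12
Why: Regioselective ortho-oxygenation of a phenol by IBX (pentavalent iodine; oxidative dearomatisation): the electron-rich ring B phenol binds iodine, oxygen is delivered within the complex to the only free ortho carbon to give the ortho-quinone, which dithionite reduces at once to the catechol, while the ring A phenol para to the ketone is too electron-poor to react and the low temperature and immediate reduction protect C2–H and the prenyl groups.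

## Compound list

1 | 2′,4′-dihydroxyacetophenone (resacetophenone) | CC(=O)c1ccc(O)cc1O | starting material
2 | (E)-3-(dimethylamino)-1-(2,4-dihydroxyphenyl)prop-2-en-1-one (enaminone) | CN(C)/C=C/C(=O)c1ccc(O)cc1O | intermediate
3 | 7-hydroxy-4H-chromen-4-one (7-hydroxychromone) | O=c1ccoc2cc(O)ccc12 | intermediate
4 | 4-hydroxyphenylboronic acid | OB(O)c1ccc(O)cc1 | starting material
5 | (2S)-7-hydroxy-2-(4-hydroxyphenyl)chroman-4-one (liquiritigenin) | Oc1ccc([C@@H]2CC(=O)c3ccc(O)cc3O2)cc1 | intermediate
6 | (2S)-7-(2-methylbut-3-en-2-yloxy)-2-[4-(2-methylbut-3-en-2-yloxy)phenyl]chroman-4-one | C=CC(C)(C)Oc1ccc([C@@H]2CC(=O)c3ccc(OC(C)(C)C=C)cc3O2)cc1 | intermediate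
7 | ring A dienone: (2S)-8-(3-methylbut-2-enyl)-2-[4-(2-methylbut-3-en-2-yloxy)phenyl]-2,3-dihydro-4H-chromene-4,7(8H)-dione (C8 unassigned) | C=CC(C)(C)Oc1ccc([C@@H]2CC(=O)C3=C(O2)C(CC=C(C)C)C(=O)C=C3)cc1 | intermediate
8 | mono-Claisen phenol: (2S)-7-hydroxy-8-(3-methylbut-2-enyl)-2-[4-(2-methylbut-3-en-2-yloxy)phenyl]chroman-4-one | C=CC(C)(C)Oc1ccc([C@@H]2CC(=O)c3ccc(O)c(CC=C(C)C)c3O2)cc1 | intermediate
9 | ring B dienone: (2S)-7-hydroxy-8-(3-methylbut-2-enyl)-2-[3-(3-methylbut-2-enyl)-4-oxocyclohexa-1,5-dien-1-yl]chroman-4-one (ring B sp3 carbon unassigned) | CC(C)=CCC1C=C([C@@H]2CC(=O)c3ccc(O)c(CC=C(C)C)c3O2)C=CC1=O | intermediate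
10 | glabrol, (2S)-7-hydroxy-2-[4-hydroxy-3-(3-methylbut-2-enyl)phenyl]-8-(3-methylbut-2-enyl)chroman-4-one | CC(C)=CCc1cc([C@@H]2CC(=O)c3ccc(O)c(CC=C(C)C)c3O2)ccc1O | intermediate
11 | ortho-quinone: (2S)-7-hydroxy-8-(3-methylbut-2-enyl)-2-[5-(3-methylbut-2-enyl)-3,4-dioxocyclohexa-1,5-dien-1-yl]chroman-4-one | CC(C)=CCC1=CC([C@@H]2CC(=O)c3ccc(O)c(CC=C(C)C)c3O2)=CC(=O)C1=O | intermediate
12 | (2S)-2-[3,4-dihydroxy-5-(3-methylbut-2-enyl)phenyl]-7-hydroxy-8-(3-methylbut-2-enyl)chroman-4-one | CC(C)=CCc1cc([C@@H]2CC(=O)c3ccc(O)c(CC=C(C)C)c3O2)cc(O)c1O | target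

## Step count and risk

Total step count: 5. Longest linear sequence: 5 steps (1 to 12; the boronic acid 4 is bought).

The three steps most likely to fail are steps 2, 4 and 5; step 5 is the riskiest.

Step 2. The two free phenols may bind the cationic Pd(OCOCF3)2/PyOx catalyst, the electron-rich boronic acid may protodeboronate, and the 7-oxygen lowers the electrophilicity of the chromone. The fallback gives up the C2–C1′ disconnection and closes ring C on a chalcone instead. It sets out from 1: aldol (Claisen–Schmidt) condensation of 1 with 4-hydroxybenzaldehyde (KOH, aq. EtOH, rt) gives isoliquiritigenin F1. A recombinant type 2 chalcone isomerase (the Medicago sativa enzyme, which accepts 6′-deoxychalcones; pH 7.5 buffer, 5% DMSO, 25 °C) then performs the enzyme-controlled oxa-Michael closure. The uncatalysed closure of a 6′-deoxychalcone is slow at this pH, so little racemic product forms. The fallback comes back to the route at 5.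

Step 4. Ring A may give some C6-prenyl isomer, and the tertiary ether of the acidic 7-phenol may lose isoprene instead of rearranging. The fallback moves the ring A shift to the chromone, where the pyranone fixes the C7–C8 bond, and replaces the ring B shift by a direct C-alkylation. It sets out from 3: etherification as in step 3 gives 7-(2-methylbut-3-en-2-yloxy)chromone F2, and heating (PhMe, 115 °C) gives 7-hydroxy-8-(3-methylbut-2-enyl)chromone F3. F3 is arylated with 4 under the step 2 conditions, run under N2 so that the ortho-prenylphenol is not cyclised oxidatively, to give (2S)-7,4′-dihydroxy-8-prenylflavanone (isobavachin) F4. The ring B prenyl is then introduced by ortho-C-alkylation of the more electron-rich 4′-phenol with 3-methylbut-2-en-1-ol on acidic Al2O3 (ClCH2CH2Cl, 80 °C, 1 equiv of the alcohol), ring A being deactivated by the ketone. The fallback comes back to the route at 10.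

Step 5. The ortho-quinone 11 can tautomerise to a quinone methide through C2–H (racemisation) or through the prenyl CH2 (chromene formation), and over-oxidation is possible. The fallback avoids any quinone by bringing both ring B oxygens and the ring B prenyl in with the boronic acid. It sets out from 3.
- Catechol is protected (MOMCl, i-Pr2NEt, CH2Cl2) as 1,2-bis(methoxymethoxy)benzene F5.
- Directed ortho-lithiation (n-BuLi, TMEDA, THF, 0 °C) and alkylation with prenyl bromide (CuBr·SMe2 cat.) give 1,2-bis(methoxymethoxy)-3-(3-methylbut-2-enyl)benzene F6.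
- Sterically controlled C–H borylation ([Ir(OMe)(cod)]2, 4,4′-di-tert-butyl-2,2′-bipyridine, B2pin2, THF, 60 °C) at the only C–H without an ortho neighbour gives the pinacol boronate F7, which is cleaved in the same pot (NaIO4, NH4OAc, aq. acetone) to [3,4-bis(methoxymethoxy)-5-(3-methylbut-2-enyl)phenyl]boronic acid F8.
- F8 is added to 3 under the step 2 conditions to give (2S)-7-hydroxy-2-[3,4-bis(methoxymethoxy)-5-prenylphenyl]chroman-4-one F9.
- The single free 7-OH is etherified as in step 3 to the 7-(2-methylbut-3-en-2-yl) ether F10, and the Claisen shift as in step 4 gives the bis-MOM ether of the target F11.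
- Mild acid (3 M HCl, MeOH, 40 °C) removes both MOM groups.

The fallback comes back to the route at 12.

## Further compounds

F1 | step 2 | isoliquiritigenin, (E)-1-(2,4-dihydroxyphenyl)-3-(4-hydroxyphenyl)prop-2-en-1-one | O=C(/C=C/c1ccc(O)cc1)c1ccc(O)cc1O
F2 | step 4 | 7-(2-methylbut-3-en-2-yloxy)-4H-chromen-4-one | O=c1ccoc2cc(OC(C)(C)C=C)ccc12
F3 | step 4 | 7-hydroxy-8-(3-methylbut-2-enyl)-4H-chromen-4-one | O=c1ccoc2c(CC=C(C)C)c(O)ccc12
F4 | step 4 | isobavachin, (2S)-7-hydroxy-2-(4-hydroxyphenyl)-8-(3-methylbut-2-enyl)chroman-4-one | Oc1ccc([C@@H]2CC(=O)c3ccc(O)c(CC=C(C)C)c3O2)cc1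
F5 | step 5 | 1,2-bis(methoxymethoxy)benzene | COCOc1ccccc1OCOC
F6 | step 5 | 1,2-bis(methoxymethoxy)-3-(3-methylbut-2-enyl)benzene | COCOc1cccc(CC=C(C)C)c1OCOC
F7 | step 5 | 2-[3,4-bis(methoxymethoxy)-5-(3-methylbut-2-enyl)phenyl]-4,4,5,5-tetramethyl-1,3,2-dioxaborolane | COCOc1cc(B2OC(C)(C)C(C)(C)O2)cc(CC=C(C)C)c1OCOC
F8 | step 5 | [3,4-bis(methoxymethoxy)-5-(3-methylbut-2-enyl)phenyl]boronic acid | COCOc1cc(B(O)O)cc(CC=C(C)C)c1OCOC
F9 | step 5 | (2S)-7-hydroxy-2-[3,4-bis(methoxymethoxy)-5-(3-methylbut-2-enyl)phenyl]chroman-4-one | COCOc1cc([C@@H]2CC(=O)c3ccc(O)cc3O2)cc(CC=C(C)C)c1OCOC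
F10 | step 5 | (2S)-7-(2-methylbut-3-en-2-yloxy)-2-[3,4-bis(methoxymethoxy)-5-(3-methylbut-2-enyl)phenyl]chroman-4-one | COCOc1cc([C@@H]2CC(=O)c3ccc(OC(C)(C)C=C)cc3O2)cc(CC=C(C)C)c1OCOC
F11 | step 5 | (2S)-7-hydroxy-8-(3-methylbut-2-enyl)-2-[3,4-bis(methoxymethoxy)-5-(3-methylbut-2-enyl)phenyl]chroman-4-one | COCOc1cc([C@@H]2CC(=O)c3ccc(O)c(CC=C(C)C)c3O2)cc(CC=C(C)C)c1OCOC
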